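**Plan**

Rings: A = para-phenylene, B = 1,2,3-trisubstituted ring with the lone OH, C = meta-phenylene, D = acyl ring with three adjacent oxygens (C1 acyl, O on C3, C4, C5).
Retrosynthetic cuts, in order: the two O–CH3 bonds; the ring A C4–O bond to O-3 of ring D (opens the 18-membered ring); the acyl C–CH2 bond between ring D and ring C; the CH2–CH2 bridge between rings A and B; the ring B C–O bond to ring C.
Forward: the B–O–C ether by nucleophilic aromatic substitution, the A–B bridge by olefination and reduction, the ring D ketone by Claisen condensation with decarboxylation, and the macrocycle last by copper-catalysed O-arylation.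
Enabling feature: in a 4-O-methyl precursor the hydroxyls on C3 and C5 of ring D are equivalent (local twofold axis through C1 and C4), so either one closes the same ring and no phenol differentiation is needed. Ring A is para-substituted with no ortho groups, so a C4–Br bond is the only helper and it is consumed in the ring closure.
Stereochemistry: the target has no stereocentre; the E alkene made on the way is reduced.

Key step: step 7

Assumption: the 18-membered ring of the target and of its dimethyl ether is taken to be conformationally mobile at room temperature, so no element of planar chirality has to be controlled.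

**Route**

Step 1
Reactants: 1 2-fluoro-3-methoxybenzaldehyde; 2 (3-hydroxyphenyl)acetic acid
Product: 3 [3-(2-formyl-6-methoxyphenoxy)phenyl]acetic acid
Conditions: K2CO3 (3 equiv), DMSO, 110 °C; then 1 M HCl
Reagents that add atoms: none
Why: Nucleophilic aromatic substitution by addition–elimination, in which the phenoxide of 2 displaces the fluoride that the ortho formyl group activates, while the carboxylate stays a spectator whose alpha-CH2 is too weakly acidic to condense with the aldehyde.

Step 2
Reactants: 3 [3-(2-formyl-6-methoxyphenoxy)phenyl]acetic acid; 4 diethyl (4-bromobenzyl)phosphonate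
Product: 5 [3-[2-[(E)-2-(4-bromophenyl)ethenyl]-6-methoxyphenoxy]phenyl]acetic acid
Conditions: KOtBu (2.3 equiv), THF/DMF, 0 °C to rt; then 1 M HCl
Reagents that add atoms: none
Why: Horner–Wadsworth–Emmons olefination of the aldehyde by the benzylic phosphonate carbanion should give the E stilbene with the potassium carboxylate inert, and the alkene geometry is of no consequence because the double bond is reduced next.

Step 3
Reactants: 5 [3-[2-[(E)-2-(4-bromophenyl)ethenyl]-6-methoxyphenoxy]phenyl]acetic acid
Product: 6 [3-[2-[2-(4-bromophenyl)ethyl]-6-methoxyphenoxy]phenyl]acetic acid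
Conditions: TsNHNH2 (6 equiv), NaOAc (8 equiv), DME/H2O, reflux
Reagents that add atoms: none
Why: Diimide reduction, a concerted syn transfer of two hydrogens from diimide generated in the flask, saturates the C=C bond and leaves the aryl C–Br bond untouched, which hydrogenation over palladium would endanger.

Step 4
Reactants: 7 methyl 3,5-dihydroxy-4-methoxybenzoate
Product: 8 methyl 4-methoxy-3,5-bis(methoxymethoxy)benzoate
Conditions: MOMCl (2.6 equiv), i-Pr2NEt (3 equiv), CH2Cl2, 0 °C to rt
Reagents that add atoms: chloromethyl methyl ether (MOMCl), COCCl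
Why: O-alkylation of the two equivalent phenols gives methoxymethyl acetals that withstand the Grignard base of step 5 and later come off with acid without touching the C–Br bond.

Step 5
Reactants: 6 [3-[2-[2-(4-bromophenyl)ethyl]-6-methoxyphenoxy]phenyl]acetic acid; 8 methyl 4-methoxy-3,5-bis(methoxymethoxy)benzoate
Product: 11 2-[3-[2-[2-(4-bromophenyl)ethyl]-6-methoxyphenoxy]phenyl]-1-[4-methoxy-3,5-bis(methoxymethoxy)phenyl]ethanone, via magnesium enediolate 9 (not isolated), via beta-keto acid 10 (not isolated)
Conditions: t-BuMgCl (3.2 equiv), THF, 60 °C; then 1 M HCl, 0 °C to 40 °C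
Reagents that add atoms: none
Why: Ivanov-type Claisen condensation, in which double deprotonation of the arylacetic acid gives enediolate 9 that is C-acylated by the non-enolisable ester 8 (whose ester carbon becomes the ketone carbon on ring D), the product being shielded from over-addition as its enolate until acidification releases beta-keto acid 10, which loses CO2 through a six-membered cyclic transition state, while the hindered t-BuMgCl should not exchange with the unactivated aryl bromide.

Step 6
Reactants: 11 2-[3-[2-[2-(4-bromophenyl)ethyl]-6-methoxyphenoxy]phenyl]-1-[4-methoxy-3,5-bis(methoxymethoxy)phenyl]ethanone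
Product: 12 2-[3-[2-[2-(4-bromophenyl)ethyl]-6-methoxyphenoxy]phenyl]-1-(3,5-dihydroxy-4-methoxyphenyl)ethanone
Conditions: conc. HCl (cat.), MeOH/THF, 50 °C
Reagents that add atoms: none
Why: Acid-catalysed acetal exchange with methanol cleaves both methoxymethyl ethers and should leave the methyl ethers, the ketone and the aryl bromide unchanged.

Step 7
Reactants: 12 2-[3-[2-[2-(4-bromophenyl)ethyl]-6-methoxyphenoxy]phenyl]-1-(3,5-dihydroxy-4-methoxyphenyl)ethanone
Product: 15 di-O-methylmarchantin G (methyl ethers at the ring B oxygen and at O-4 of ring D; O-5 of ring D free), via cesium phenolate 13 (not isolated), via copper metallacycle 14 (not isolated)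
Conditions: CuI (0.3 equiv), N,N-dimethylglycine (0.6 equiv), Cs2CO3 (3 equiv), degassed 1,4-dioxane, 100 °C, syringe-pump addition of 12 over 12 h to 2 mM
Reagents that add atoms: none
Why: Ullmann-type diaryl ether synthesis run intramolecularly: Cs2CO3 turns one ring D hydroxyl into phenolate 13, which binds glycinate-ligated monovalent copper; oxidative addition of the ring A C4–Br bond then gives the 19-membered trivalent copper metallacycle 14, and C–O reductive elimination contracts it to the 18-membered ring and returns monovalent copper. The closest known reaction type is the copper-catalysed macrocyclising O-arylation of a phenol by an unactivated aryl bromide that closes diaryl ether cyclophanes such as the macrocyclic diarylheptanoids. The only ring closed is the 18-membered macrocycle, by ipso substitution at C4 of ring A with the breaking C–Br bond outside the new ring (exo mode), reached through ring contraction of 14. No stereocentre is formed, so no stereocontrol is required. Site selectivity is not needed because the C3 and C5 hydroxyls of ring D are equivalent, so either closes the same ring, the statistical factor of two helps cyclisation, and the untouched hydroxyl becomes the C5 hydroxyl of the target. The step does need intramolecular to beat intermolecular coupling, which slow addition to 2 mM should secure, and O- to beat C-arylation at the ketone alpha-CH2, which is expected because that carbon could only close a strained 13-membered para,meta-cyclophane and because the phenolate binds copper in dioxane far better than an enolate forms.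

Step 8
Reactants: 15 di-O-methylmarchantin G
Product: 17 marchantin G, via boron ester 16 (not isolated)
Conditions: BBr3 (6 equiv), CH2Cl2, −78 °C to 0 °C; then H2O
Reagents that add atoms: none
Why: Lewis-acid demethylation, in which BBr3 coordinates each methyl ether oxygen and bromide attacks the methyl group to give boron ester 16 that water hydrolyses, should free the ring B phenol and the ring D catechol while diaryl ethers and the aryl ketone are inert at this temperature.

**Compound list**

1 | 2-fluoro-3-methoxybenzaldehyde | COc1cccc(C=O)c1F | starting material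
2 | (3-hydroxyphenyl)acetic acid | OC(=O)Cc1cccc(O)c1 | starting material
3 | [3-(2-formyl-6-methoxyphenoxy)phenyl]acetic acid | OC(=O)Cc1cccc(Oc2c(C=O)cccc2OC)c1 | intermediate
4 | diethyl (4-bromobenzyl)phosphonate | CCOP(=O)(Cc1ccc(Br)cc1)OCC | starting material
5 | [3-[2-[(E)-2-(4-bromophenyl)ethenyl]-6-methoxyphenoxy]phenyl]acetic acid | OC(=O)Cc1cccc(Oc2c(/C=C/c3ccc(Br)cc3)cccc2OC)c1 | intermediate
6 | [3-[2-[2-(4-bromophenyl)ethyl]-6-methoxyphenoxy]phenyl]acetic acid | OC(=O)Cc1cccc(Oc2c(CCc3ccc(Br)cc3)cccc2OC)c1 | intermediate
7 | methyl 3,5-dihydroxy-4-methoxybenzoate | COC(=O)c1cc(O)c(OC)c(O)c1 | starting material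
8 | methyl 4-methoxy-3,5-bis(methoxymethoxy)benzoate | COC(=O)c1cc(OCOC)c(OC)c(OCOC)c1 | intermediate
9 | bis(chloromagnesium) enediolate of 6 (1,1-bis(chloromagnesiooxy)-2-arylethene) | Cl[Mg]OC(O[Mg]Cl)=Cc1cccc(Oc2c(CCc3ccc(Br)cc3)cccc2OC)c1 | intermediate
10 | racemic 2-[3-[2-[2-(4-bromophenyl)ethyl]-6-methoxyphenoxy]phenyl]-3-[4-methoxy-3,5-bis(methoxymethoxy)phenyl]-3-oxopropanoic acid | OC(=O)C(C(=O)c1cc(OCOC)c(OC)c(OCOC)c1)c1cccc(Oc2c(CCc3ccc(Br)cc3)cccc2OC)c1 | intermediate
11 | 2-[3-[2-[2-(4-bromophenyl)ethyl]-6-methoxyphenoxy]phenyl]-1-[4-methoxy-3,5-bis(methoxymethoxy)phenyl]ethanone | O=C(Cc1cccc(Oc2c(CCc3ccc(Br)cc3)cccc2OC)c1)c1cc(OCOC)c(OC)c(OCOC)c1 | intermediate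
12 | 2-[3-[2-[2-(4-bromophenyl)ethyl]-6-methoxyphenoxy]phenyl]-1-(3,5-dihydroxy-4-methoxyphenyl)ethanone | O=C(Cc1cccc(Oc2c(CCc3ccc(Br)cc3)cccc2OC)c1)c1cc(O)c(OC)c(O)c1 | intermediate
13 | mono-cesium phenolate of 12 (at one of the two equivalent ring D hydroxyls) | O=C(Cc1cccc(Oc2c(CCc3ccc(Br)cc3)cccc2OC)c1)c1cc(O)c(OC)c([O-])c1.[Cs+] | intermediate
14 | 19-membered metallacycle of trivalent copper bearing ring A C4 (aryl), ring D O-3 (aryloxide) and N,N-dimethylglycinate | O=C1Cc2cccc(c2)Oc2c(OC)cccc2CCc2ccc(cc2)[Cu](OC(=O)CN(C)C)Oc2cc1cc(O)c2OC | intermediate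
15 | di-O-methylmarchantin G (ring B OMe; ring D 4-OMe, 5-OH) | O=C1Cc2cccc(c2)Oc2c(OC)cccc2CCc2ccc(cc2)Oc2cc1cc(O)c2OC | intermediate
16 | boron ester of marchantin G (ring B O–BBr2; ring D O-4/O-5 as 2-bromo-1,3,2-benzodioxaborole) | O=C1Cc2cccc(c2)Oc2c(OB(Br)Br)cccc2CCc2ccc(cc2)Oc2cc1cc3OB(Br)Oc23 | intermediate
17 | marchantin G | O=C1Cc2cccc(c2)Oc2c(O)cccc2CCc2ccc(cc2)Oc2cc1cc(O)c2O | target

**Step count and risks**

Total step count: 8. Longest linear sequence: 7 steps (steps 1, 2, 3, 5, 6, 7, 8); step 4 is the one-step side branch.

Steps most likely to fail: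

Step 7. Intermolecular O-arylation may outrun ring closure and give oligomers, and the ketone alpha-CH2 may be deprotonated at 100 °C and then be arylated at carbon or oxidised by traces of air. Fallback: reverse the roles at copper so that the coupling runs at room temperature without carbonate base. Starting from 12, palladium-catalysed borylation (B2(OH)4, Pd(OAc)2/XPhos, KOAc, EtOH, 80 °C) should give [4-[2-[2-[3-[2-(3,5-dihydroxy-4-methoxyphenyl)-2-oxoethyl]phenoxy]-3-methoxyphenyl]ethyl]phenyl]boronic acid F1. Oxidative Chan–Lam macrocyclisation of this acid (Cu(OAc)2, pyridine, 4 Å molecular sieves, CH2Cl2, air, rt, 1 mM) proceeds by transmetalation to divalent copper and reductive elimination from trivalent copper, and returns to the route at 15.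

Step 5. The enediolate may be acylated only sluggishly by the electron-rich ester, and prolonged heating with the Grignard base may start bromine–magnesium exchange at ring A or proton transfer that stops the condensation. Fallback: a stepwise low-temperature Claisen route. Starting from 6, esterification (MeI, K2CO3, DMF) should give methyl [3-[2-[2-(4-bromophenyl)ethyl]-6-methoxyphenoxy]phenyl]acetate F2. Its lithium enolate (LiN(SiMe3)2, THF, −78 °C) is acylated by 8 on warming to 0 °C to give racemic methyl 2-[3-[2-[2-(4-bromophenyl)ethyl]-6-methoxyphenoxy]phenyl]-3-[4-methoxy-3,5-bis(methoxymethoxy)phenyl]-3-oxopropanoate F3. Krapcho dealkoxycarbonylation (LiCl, DMSO/H2O, 130 °C) then returns to the route at 11.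

Step 1. Substitution at the fluoride may be slow because the neighbouring methoxy group hinders and deactivates the ring, so that base-induced disproportionation of the aldehyde takes over. Fallback: replace addition–elimination by a copper-catalysed coupling that does not depend on the electrophilicity of the ring. Starting from 2, Ullmann coupling with 2-bromo-3-methoxybenzaldehyde F4 (CuI, picolinic acid, K3PO4, DMSO, 90 °C; then 1 M HCl), in which the ortho formyl group assists oxidative addition at monovalent copper, returns to the route at 3.

Further compounds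
F1 | step 7 | [4-[2-[2-[3-[2-(3,5-dihydroxy-4-methoxyphenyl)-2-oxoethyl]phenoxy]-3-methoxyphenyl]ethyl]phenyl]boronic acid | O=C(Cc1cccc(Oc2c(CCc3ccc(B(O)O)cc3)cccc2OC)c1)c1cc(O)c(OC)c(O)c1
F2 | step 5 | methyl [3-[2-[2-(4-bromophenyl)ethyl]-6-methoxyphenoxy]phenyl]acetate | COC(=O)Cc1cccc(Oc2c(CCc3ccc(Br)cc3)cccc2OC)c1
F3 | step 5 | racemic methyl 2-[3-[2-[2-(4-bromophenyl)ethyl]-6-methoxyphenoxy]phenyl]-3-[4-methoxy-3,5-bis(methoxymethoxy)phenyl]-3-oxopropanoate | COC(=O)C(C(=O)c1cc(OCOC)c(OC)c(OCOC)c1)c1cccc(Oc2c(CCc3ccc(Br)cc3)cccc2OC)c1
F4 | step 1 | 2-bromo-3-methoxybenzaldehyde | COc1cccc(C=O)c1Br
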